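The amounts at the end of a flask sort into two groups: substrate and intermediate, which together form the pool, and target and side product, which hold what has drained from it.

the same everywhere: substrate 0.20 M
- Wednesday's: coupling partner 0.21 M; catalyst 0.29 mM; run made earlier
- Saturday's: coupling partner 0.21 M; catalyst 0.68 mM; run made earlier
- elm: coupling partner 0.210 M; catalyst 0.40 mM; time 2.5 min
- maple: coupling partner 0.210 M; catalyst 0.60 mM; time 2.5 min
- alder: coupling partner 0.210 M; catalyst 0.90 mM; time 2.5 min

| run | time / min | target / % | side product / % | substrate / % | intermediate / % |
|---|---|---|---|---|---|
| Wednesday's | 0.200 | 2.0 | 0.4 | 67.8 | 32.1 |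
| Wednesday's | 0.333 | 1.9 | 0 | 56.2 | 40.8 |
| Wednesday's | 0.500 | 4.5 | 0.3 | 47.5 | 47.6 |
| Wednesday's | 0.667 | 3.7 | 0 | 42.4 | 52.6 |
| Wednesday's | 1.00 | 4.2 | 2.2 | 37.0 | 54.8 |
| Wednesday's | 1.50 | 10.3 | 4.1 | 34.2 | 51.7 |
| Wednesday's | 2.50 | 15.9 | 7.7 | 29.1 | 45.8 |
| Saturday's | 0.167 | 1.0 | 0 | 53.0 | 45.6 |
| Saturday's | 0.417 | 7.5 | 0.2 | 38.1 | 53.6 |
| Saturday's | 0.667 | 10.9 | 2.8 | 34.2 | 51.8 |
| Saturday's | 1.00 | 16.6 | 3.6 | 32.0 | 46.3 |
| Saturday's | 1.50 | 23.3 | 7.6 | 26.2 | 41.4 |
| Saturday's | 2.00 | 27.7 | 11.6 | 23.8 | 37.1 |
| Saturday's | 2.50 | 31.3 | 17.7 | 21.1 | 32.0 |

(standard deviation of a reading: 1 percentage point)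

- percentages count the substrate that a species holds: one side product counts as two
- the earlier runs were read with a standard deviation of 1 percentage point

1. which of these there is most of at the end, counted by the substrate in it, elm (target / substrate / intermediate / side product)
2. which of these there is most of at the end, counted by the substrate in it, maple (target / substrate / intermediate / side product)
3. which of these there is most of at the end, counted by the substrate in it, alder (target / substrate / intermediate / side product)
4. amount of the one of these that there is most of at the end, in percent of the substrate charged, elm
5. amount of the one of these that there is most of at the end, in percent of the substrate charged, maple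
6. amount of the one of these that there is most of at the end, in percent of the substrate charged, alder

At the last reading the pool stood at 74.9% in Wednesday's flask and 53.1% in Saturday's. On average, intermediate held 0.607 of the pool, and target held 0.656 of the drained part. Intermediate is therefore that first share of the pool, target the second share of the remainder, and the two are level at 51.9%. This is the crossing pool, the fraction of the charge left in the pool when intermediate and target hold equal amounts. The last reading of Saturday's flask stood just above it, with target read at 31.3% and intermediate at 32.0%, a gap inside the scatter of 1 point.

Alder carries more catalyst than Saturday's flask, and Saturday's larger catalyst charge left a smaller pool than Wednesday's, so 53.1% is taken as the bound on alder's pool from above. As read, Wednesday's flask lost more of its pool, logarithmically, per unit of catalyst than Saturday's. If that loss per unit of catalyst does not rise with the charge, Saturday's loss carried to alder gives an estimated bound from below, 43.3%. That lower pool bounds alder's target from above at 56.7%. Wednesday's target share, the larger of the two read, tightens this to 38.2%, and Saturday's share with the upper pool gives 30.0% from below. The crossing pool lies near the top of alder's pool bracket, so this reckoning favours target there. Saturday's loss gives intermediate 41.8% in elm and 34.7% in maple.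

The forecast names intermediate at 41% in elm, intermediate at 35% in maple and target at 34.5% in alder: “leads in elm and maple, while target overtakes it in alder”. Its alder value stands above the lower bound and below the upper.

The flasks end with intermediate at 41.3% in elm, intermediate at 34.8% in maple and target at 37.1% in alder.

    substrate + target → side product (k = 0.0509 L mol⁻¹ s⁻¹)
    substrate + catalyst ⇌ catalyst + intermediate (K = 1.60, k = 128 L mol⁻¹ s⁻¹)
    2 substrate → homo dimer (k = 6.96 × 10⁻⁵ L mol⁻¹ s⁻¹)
    coupling partner + catalyst + intermediate → catalyst + target (k = 52.9 L² mol⁻² s⁻¹)

Alder's pool of 45.6% lies below the crossing pool, with target ahead, and homo dimer, a species not among those read, holds 0.0422% of the charge in alder at the end. A neighbouring flask, alder with its coupling partner cut to 0.13 M, ends with a pool of 61.8%, higher than the crossing pool, and there intermediate at 37.9% stands ahead of target at 24.7%.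

The numbers in the tables were generated by integration with made-up constants; scatter was added.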